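## The problem

Target 27 is an achiral diaryl ether. Ring A is a 5-pentylresorcinol that carries the ether oxygen on the carbon between one hydroxyl and the pentyl group; ring B is a methyl benzoate with the ether oxygen at C2, a methoxy group at C4 and a pentanoyl group at C6. The ether oxygen therefore has three ortho neighbours (hydroxyl and pentyl on ring A, the ester on ring B), so joining two finished rings would pair a hindered, electron-rich aryl partner with a hydrogen-bonded, electron-poor salicylate phenol. There are no stereocentres; the control problems are regiochemical, namely which ring A oxygen ends up beside the ether and how three phenolic oxygens are told apart so that two end free and one methylated. Ring B is fragile: a 2-acylbenzoate closes to an indane-1,3-dione under alkoxide, the butyl ketone is enolisable, and an aryl ketone with gamma hydrogens fragments under ultraviolet light (Norrish type 2). Finished ring A is a very electron-rich resorcinol, sensitive to oxidants and electrophiles, so it is best formed late and without protecting-group traffic. The enabling feature is the ring A pattern C1' (aryloxy), C2' (OH), C4' (oxygen, meta to C2') and C6' (pentyl), which is what a vinylketene and an alkoxyalkyne deliver in a benzannulation: C2' from the ketene carbonyl, C3' and C4' from the alkyne, C5' from a diazo carbon, and C6' and C1' from an enol-ether double bond. The hindered C–O bond can then be made at an sp2 enol carbon by addition–elimination instead of at an aryl carbon.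

## Retrosynthesis

**27 from 26.** Only the O–tert-butyl bond at C4' of ring A is cut. The tert-butyl group is not a protecting group added for its own sake; it arrives with the alkyne in the ring-forming step. It is the one alkyl group that acid removes without touching the ring B methyl ether, the methyl ester or the ketone. The forward step has to keep the freed tert-butyl cation off the resorcinol ring.

**26 from 17 and 21 (key disconnection).** Ring A is taken apart completely: the bonds C1'–C2', C2'–C3', C4'–C5' and C5'–C6' are cut. This leads back to the beta-aryloxy vinyl diazoketone 17 and tert-butoxyethyne 21, by way of vinylketene 22, cyclobutenone 23, dienylketene 24 and cyclohexadienone 25. Cutting the diaryl ether C–O bond instead would require a tri-ortho-substituted Ullmann-type coupling and a regiodefined, doubly protected ring A phenol. The benzannulation cut places OH, O-tert-butyl, pentyl and aryloxy by connectivity alone and leaves the two ring A oxygens differentiated. The precursor is much simpler: one aromatic ring and no ring A phenol chemistry. The forward step must generate the ketene without ultraviolet light (ring B ketone) and must unite ketene and ynol ether in one orientation.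

**17 from 14 via 16 and 15.** The bond between the enone carbonyl carbon and the diazo carbon is cut, giving acid chloride 16, then acid 15 and its tert-butyl ester 14. Acylation of a diazoalkane is preferred over diazo transfer to a methyl ketone, because strong-base enolisation would not distinguish that ketone from the ring B butyl ketone. The tert-butyl ester is chosen because acid removes it beside the ring B methyl ester, whereas aqueous NaOH would attack the beta-aryloxy acrylate at the beta carbon. The forward steps must leave the enol ether and ring B untouched.

**14 from 9 and 13.** The vinyl C–O bond is cut, giving salicylate phenol 9 and enol tosylate 13. This is the hindered ether bond of the target, made here as a vinylogous carbonate by addition–elimination at an acceptor-activated sp2 carbon, which needs only K2CO3 as base. The forward reaction must deliver oxygen to carbon (not to sulfur) and must not enolise the ring B ketone.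

**13 from 10 via 12 and 11.** The C–C bond between C2 of the heptanoate and the formyl carbon is cut. Enol tosylate 13 comes from formyl ester 12, which comes from tert-butyl heptanoate 11 by crossed Claisen formylation, and 11 from heptanoic acid 10. The pentyl chain of ring A is thus bought as heptanoic acid.

**9 from 1.** The C2 methyl ether of ester 8 is cut selectively (it is the one chelated by the ester), giving 9. Ester 8 comes from keto acid 7, and 7 from phthalide 5 by saponification to the sodium hydroxy carboxylate 6 and oxidation of its benzylic alcohol. The carboxyl carbon of 5 is cut back, through hydroxy acid 4, to aryl bromide 3, and the butyl group back to aldehyde 2, which is the bromination product of 3,5-dimethoxybenzaldehyde 1. Carrying the ketone as a phthalide through the organolithium step avoids any ketone protecting group, and bromination ortho to the formyl group fixes the 1,2,3,5 pattern of ring B at the outset.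

**21 from 18.** The alkyne C–O bond is traced to trichloroethylene 18 by way of dichlorovinyl ether 19 and lithium acetylide 20. The ynol ether is made fresh because it is volatile and thermally labile.

## Roads not taken

**Alternative 1: ring B aryne, phenoxide capture, then carboxylation.**
- Cut: the diaryl ether C–O bond at ring B C2 and the ring B C1–carboxyl bond.
- Forward key step: CsF releases the aryne from silyl triflate A2. The potassium salt of ring A phenol A3 adds at the aryne carbon remote from the ketal, and the aryl anion next to the ketal is carboxylated by CO2 to give acid A1.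
- Merits: two bonds in one flask; an aryne is largely indifferent to the steric crowding that defeats Ullmann couplings; no diazo compound or photochemistry.
- Weak points for this target:
  - Regiochemistry of phenoxide addition rests only on the bulk of the ketal-bearing substituent; the methoxy group is too remote to help.
  - The aryl anion can be protonated, or add to a second aryne, before carboxylation occurs.
  - A2 needs a multistep synthesis, including ketalisation of a hindered aryl ketone.
  - A3 needs regioselective oxygenation of an olivetol derivative and two protecting groups.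
  - Esterification and a global deprotection follow.
- Comparison: this road is more convergent, probably shorter in its longest line, and safer on scale. The chosen plan sets against it complete regiochemical certainty (every ring A substituent is fixed by connectivity in 17), no protecting group on ring B, and no separate synthesis of an oxidised ring A.

**Alternative 2: Michael–Claisen annulation of ring A onto an alpha-aryloxy enone.**
- Cut: ring A bonds C5'–C6' and C3'–C4'.
- Forward key step: dimethyl malonate A6 with NaOMe adds to the beta carbon of enone A5. The methyl ketone enolate then attacks a malonate ester and closes the six-membered 1,3-dione A4.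
- Merits: it builds ring A on the pre-formed ether oxygen, as the chosen plan does, but from cheap reagents with robust, scalable carbonyl chemistry.
- Weak points:
  - A4 is at the cyclohexanedione oxidation level, so ester hydrolysis, decarboxylation and a dehydrogenation are still needed. Oxidative aromatisation must be done next to an electron-rich ring B.
  - The NaOMe conditions force the ring B ketone into a ketal, to prevent indanedione formation.
  - A5 needs a regioselective aldol condensation on an aryloxyacetone.
- Comparison: this road is better in cost and in avoiding energetic reagents. The chosen plan delivers ring A at the aromatic oxidation level directly, under near-neutral conditions that need no ketal, with the two ring A oxygens already differentiated.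

**Alternative 3: aryloxy pyrone Diels–Alder building ring B.**
- Cut: ring B bonds C1–C2 and C5–C6.
- Forward key step: heating 6-aryloxy-4-methoxy-2-pyrone A8 with alkynoate A9 gives a bicyclic adduct that loses carbon dioxide and leaves the fully substituted ring B in A7.
- Merits: the ether bond is made early on a pyrone, where it is easy. The congested tetrasubstituted ring B appears in one step. One acid treatment (two methoxymethyl ethers and the ketal) then gives the target, so the endgame is as short as in the chosen plan.
- Weak points:
  - 4-Methoxy-2-pyrones are sluggish dienes, and A9 is an internal alkyne with a bulky ketal at the reacting carbon, so forcing temperatures are expected.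
  - The phenol A3 of alternative 1 is again required, with its protecting groups.
  - Three building blocks (A3, A8, A9) must be made.
- Comparison: regiochemistry is electronically well matched and the convergence is higher. The chosen plan sets against it mild conditions (room-temperature light, then 80 °C), a ring A that never needs protection, and starting materials that are bulk chemicals.

Key step: step 16

Remark on the chemistry: the target has no stereocentres. The enol-ether double bond of 13–17 is drawn E throughout, and either isomer would serve because the geometry is erased when ring A aromatises. The sp3 centres of 3, 4, 5, 6, 12, 23 and 25 are racemic and are all lost. tert-Butoxyethyne is prepared on the route and is not assumed to be purchasable.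

## Route

Step 1
Reactants: 1 3,5-dimethoxybenzaldehyde
Product: 2 2-bromo-3,5-dimethoxybenzaldehyde
Conditions: NBS, MeCN, 0 °C → rt
Reagents that add atoms: N-bromosuccinimide, O=C1CCC(=O)N1Br
Why: Electrophilic aromatic bromination; the position ortho to the formyl group is para to one methoxy and ortho to the other and is less crowded than the position between the two methoxy groups, so the 2-bromo isomer should dominate.

Step 2
Reactants: 2 2-bromo-3,5-dimethoxybenzaldehyde
Product: 3 1-(2-bromo-3,5-dimethoxyphenyl)pentan-1-ol (racemic)
Conditions: n-BuMgCl, THF, −78 → 0 °C; aq NH4Cl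
Reagents that add atoms: butylmagnesium chloride, CCCC[Mg]Cl
Why: Grignard addition to an aryl aldehyde is far faster than bromine–magnesium exchange at low temperature, so the aryl bromide should survive; the new carbinol centre is racemic and is oxidised away in step 4.

Step 3
Reactants: 3 1-(2-bromo-3,5-dimethoxyphenyl)pentan-1-ol
Product: 5 3-butyl-5,7-dimethoxy-2-benzofuran-1(3H)-one, via hydroxy acid 4 (not isolated)
Conditions: n-BuLi (2.2 equiv), THF, −78 °C; CO2; 2 M HCl, rt
Reagents that add atoms: carbon dioxide, O=C=O
Why: The first equivalent of base forms the alkoxide and the second effects bromine–lithium exchange (Parham-type dianion); carboxylation of the aryllithium and acidification give hydroxy acid 4, which lactonises spontaneously to the five-membered phthalide, a convenient purification point.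

Step 4
Reactants: 5 3-butyl-5,7-dimethoxy-2-benzofuran-1(3H)-one
Product: 7 2,4-dimethoxy-6-pentanoylbenzoic acid, via sodium hydroxy carboxylate 6 (not isolated)
Conditions: NaOH, H2O, 80 °C; KMnO4, 0 °C → rt; filter; HCl
Reagents that add atoms: sodium hydroxide, [Na+].[OH-]
Why: Lactone saponification gives the sodium carboxylate 6, whose secondary benzylic alcohol is oxidised by cold alkaline KMnO4 to the ketone, the classical conversion of 3-alkylphthalides into 2-acylbenzoic acids; acidification then releases 7, which may exist partly as its ring-closed lactol tautomer.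

Step 5
Reactants: 7 2,4-dimethoxy-6-pentanoylbenzoic acid
Product: 8 methyl 2,4-dimethoxy-6-pentanoylbenzoate
Conditions: MeI, K2CO3, DMF, rt
Reagents that add atoms: iodomethane, CI
Why: SN2 alkylation of the carboxylate is insensitive to the two ortho substituents and gives the open-chain (normal) methyl ester, where acid-catalysed esterification would favour the cyclic pseudo-ester.

Step 6
Reactants: 8 methyl 2,4-dimethoxy-6-pentanoylbenzoate
Product: 9 methyl 2-hydroxy-4-methoxy-6-pentanoylbenzoate
Conditions: BCl3, CH2Cl2, −78 → 0 °C; H2O
Reagents that add atoms: none
Why: Chelation-controlled Lewis-acid demethylation; boron bridges the ester carbonyl and the adjacent C2 methoxy oxygen, so only that ether is cleaved, while the C4 methoxy group has no neighbouring carbonyl and should remain.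

Step 7
Reactants: 10 heptanoic acid
Product: 11 tert-butyl heptanoate
Conditions: 2-methylpropene, cat. H2SO4, CH2Cl2, rt, pressure bottle
Reagents that add atoms: 2-methylpropene, C=C(C)C
Why: Acid-catalysed addition of the carboxylic acid to isobutene is the standard atom-economical tert-butyl ester synthesis.

Step 8
Reactants: 11 tert-butyl heptanoate
Product: 12 tert-butyl 2-formylheptanoate (racemic, in equilibrium with its enol)
Conditions: LiN(iPr)2 (2.1 equiv), THF, −78 °C; HCO2Et, −78 → 0 °C; aq NH4Cl
Reagents that add atoms: ethyl formate, CCOC=O
Why: Crossed Claisen formylation of the ester enolate with a non-enolisable formate; the bulky tert-butyl ester suppresses self-condensation and the product is held as its stable enolate until work-up.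

Step 9
Reactants: 12 tert-butyl 2-formylheptanoate
Product: 13 tert-butyl (2E)-2-{[(4-methylbenzenesulfonyl)oxy]methylidene}heptanoate
Conditions: TsCl, N-methylimidazole, Et3N, CH2Cl2, 0 °C
Reagents that add atoms: 4-methylbenzenesulfonyl chloride, Cc1ccc(cc1)S(Cl)(=O)=O
Why: O-Sulfonylation of the formyl ester enol with the tosyl chloride/N-methylimidazole/amine system is an established route to beta-tosyloxy acrylates; the E isomer is expected to predominate, and the geometry is not decisive because the next step is an addition–elimination.

Step 10
Reactants: 9 methyl 2-hydroxy-4-methoxy-6-pentanoylbenzoate; 13 tert-butyl (2E)-2-{[(4-methylbenzenesulfonyl)oxy]methylidene}heptanoate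
Product: 14 tert-butyl (2E)-2-{[5-methoxy-2-(methoxycarbonyl)-3-pentanoylphenoxy]methylidene}heptanoate
Conditions: K2CO3, DABCO (20 mol %), MeCN, rt → 40 °C
Reagents that add atoms: none
Why: Nucleophilic vinylic substitution by addition–elimination at the acceptor-activated beta carbon, accelerated by the amine through a vinylammonium intermediate; K2CO3 deprotonates only the phenol, not the ring B ketone, and reversible addition should deliver the more stable E enol ether.

Step 11
Reactants: 14 tert-butyl (2E)-2-{[5-methoxy-2-(methoxycarbonyl)-3-pentanoylphenoxy]methylidene}heptanoate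
Product: 15 (2E)-2-{[5-methoxy-2-(methoxycarbonyl)-3-pentanoylphenoxy]methylidene}heptanoic acid
Conditions: CF3CO2H/CH2Cl2 (1:3), 0 °C → rt
Reagents that add atoms: none
Why: Acidolysis of the tert-butyl ester through the tert-butyl cation; the beta-aryloxy acrylate is a vinylogous carbonate and resists protonation, and the methyl ester, ketone and methyl ether are inert to anhydrous acid.

Step 12
Reactants: 15 (2E)-2-{[5-methoxy-2-(methoxycarbonyl)-3-pentanoylphenoxy]methylidene}heptanoic acid
Product: 16 (2E)-2-{[5-methoxy-2-(methoxycarbonyl)-3-pentanoylphenoxy]methylidene}heptanoyl chloride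
Conditions: (COCl)2, cat. DMF, CH2Cl2, 0 °C → rt; evaporate
Reagents that add atoms: oxalyl chloride, ClC(=O)C(Cl)=O
Why: Vilsmeier-catalysed acid chloride formation under near-neutral conditions; the acid has no alpha hydrogen, so ketene formation is not a concern, and the crude chloride is used directly.

Step 13
Reactants: 16 (2E)-2-{[5-methoxy-2-(methoxycarbonyl)-3-pentanoylphenoxy]methylidene}heptanoyl chloride
Product: 17 methyl 2-{[(1E)-2-(diazoacetyl)hept-1-en-1-yl]oxy}-4-methoxy-6-pentanoylbenzoate
Conditions: CH2N2 (3 equiv), Et2O, 0 °C, dark
Reagents that add atoms: diazomethane, C=[N+]=[N-]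
Why: Arndt–Eistert-type acylation of diazomethane, with the excess reagent consuming the hydrogen chloride; the double bond is trisubstituted and carries an oxygen donor at the beta carbon, so it should be a poor dipolarophile, and the unactivated ring B ketone does not react with diazomethane without a Lewis acid.

Step 14
Reactants: 18 trichloroethylene
Product: 19 2-{[(E)-1,2-dichloroethenyl]oxy}-2-methylpropane (tert-butyl (E)-1,2-dichlorovinyl ether)
Conditions: KOtBu, THF, −40 °C → rt
Reagents that add atoms: potassium tert-butoxide, CC(C)(C)[O-].[K+]
Why: Base-induced loss of hydrogen chloride gives dichloroacetylene in situ, to which the alkoxide adds in an anti sense; this is the established entry to 1,2-dichlorovinyl ethers as ynol ether precursors.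

Step 15
Reactants: 19 2-{[(E)-1,2-dichloroethenyl]oxy}-2-methylpropane
Product: 21 tert-butoxyethyne, via lithium tert-butoxyethynide 20 (not isolated)
Conditions: n-BuLi (2.2 equiv), Et2O, −78 → −40 °C; aq NH4Cl, −78 °C; kept as a cold ethereal solution
Reagents that add atoms: none
Why: Deprotonation and beta-elimination give the chloroalkynyl ether, chlorine–lithium exchange gives acetylide 20 and protonation gives the terminal ynol ether; 21 is assayed and used as a cold solution because it loses 2-methylpropene on warming.

Step 16
Reactants: 17 methyl 2-{[(1E)-2-(diazoacetyl)hept-1-en-1-yl]oxy}-4-methoxy-6-pentanoylbenzoate; 21 tert-butoxyethyne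
Product: 26 methyl 2-(4-tert-butoxy-2-hydroxy-6-pentylphenoxy)-4-methoxy-6-pentanoylbenzoate, via vinylketene 22 (not isolated), via cyclobutenone 23 (not isolated), via dienylketene 24 (not isolated), via cyclohexadienone 25 (not isolated)
Conditions: 21 (4 equiv), CH2Cl2 (0.02 M), blue LEDs (440 nm), 20 °C; evaporate; toluene, 80 °C
Reagents that add atoms: none
Why: Blue light excites only the diazoketone of 17, which loses nitrogen with 1,2-shift of the alkenyl group (Wolff rearrangement) to vinylketene 22, while the ring B aryl ketone does not absorb at this wavelength and so should escape Norrish gamma-hydrogen abstraction. The nucleophilic unsubstituted carbon of 21 attacks the ketene carbonyl carbon and the pair closes in a 2+2 sense to the 3-tert-butoxy-4-alkenylcyclobutenone 23. Excess 21 is removed before heating because it would fragment to ketene and 2-methylpropene and acylate the product. At 80 °C 23 opens reversibly by four-electron electrocyclic cleavage to dienylketene 24, and the isomer with ketene and enol-ether alkene cis closes ring A by thermal six-electron disrotatory electrocyclisation between the ketene carbon and the aryloxy-bearing carbon, giving cyclohexadienone 25, which enolises to phenol 26. The closest known reaction type is the vinylketene–alkoxyalkyne benzannulation in its photochemical Wolff form, here run with visible light. Four ring bonds are new (one from the 1,2-shift, two from the 2+2 union, one from the electrocyclisation), and no stereocentre survives because the sp3 centres of 23 and 25 and the enol-ether geometry are erased on aromatisation. The one selectivity needed, the orientation of the ketene–alkyne union, follows from the polarity of the ynol ether and puts the tert-butoxy carbon meta to the new hydroxyl and para to the ether carbon.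

Step 17
Reactants: 26 methyl 2-(4-tert-butoxy-2-hydroxy-6-pentylphenoxy)-4-methoxy-6-pentanoylbenzoate
Product: 27 methyl 2-(2,4-dihydroxy-6-pentylphenoxy)-4-methoxy-6-pentanoylbenzoate
Conditions: CF3CO2H/CH2Cl2 (1:3), 1,3-dimethoxybenzene (10 equiv), 0 °C → rt
Reagents that add atoms: none
Why: Acidolysis of the aryl tert-butyl ether by alkyl–oxygen cleavage; the methyl ether, methyl ester, ketone and diaryl ether are stable to the acid, and the excess of 1,3-dimethoxybenzene traps the tert-butyl cation by Friedel–Crafts alkylation before it can alkylate the resorcinol ring.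

## Compound list

1 | 3,5-dimethoxybenzaldehyde | COc1cc(OC)cc(C=O)c1 | starting material
2 | 2-bromo-3,5-dimethoxybenzaldehyde | COc1cc(OC)c(Br)c(C=O)c1 | intermediate
3 | 1-(2-bromo-3,5-dimethoxyphenyl)pentan-1-ol (racemic) | CCCCC(O)c1cc(OC)cc(OC)c1Br | intermediate
4 | 2-(1-hydroxypentyl)-4,6-dimethoxybenzoic acid (racemic; formed on acidification, not isolated) | CCCCC(O)c1cc(OC)cc(OC)c1C(=O)O | intermediate
5 | 3-butyl-5,7-dimethoxy-2-benzofuran-1(3H)-one (racemic) | CCCCC1OC(=O)c2c(OC)cc(OC)cc12 | intermediate
6 | sodium 2-(1-hydroxypentyl)-4,6-dimethoxybenzoate (racemic, not isolated) | CCCCC(O)c1cc(OC)cc(OC)c1C(=O)[O-].[Na+] | intermediate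
7 | 2,4-dimethoxy-6-pentanoylbenzoic acid | CCCCC(=O)c1cc(OC)cc(OC)c1C(=O)O | intermediate
8 | methyl 2,4-dimethoxy-6-pentanoylbenzoate | CCCCC(=O)c1cc(OC)cc(OC)c1C(=O)OC | intermediate
9 | methyl 2-hydroxy-4-methoxy-6-pentanoylbenzoate | CCCCC(=O)c1cc(OC)cc(O)c1C(=O)OC | intermediate
10 | heptanoic acid | CCCCCCC(=O)O | starting material
11 | tert-butyl heptanoate | CCCCCCC(=O)OC(C)(C)C | intermediate
12 | tert-butyl 2-formylheptanoate (racemic) | CCCCCC(C=O)C(=O)OC(C)(C)C | intermediate
13 | tert-butyl (2E)-2-{[(4-methylbenzenesulfonyl)oxy]methylidene}heptanoate | CCCCC/C(=C\OS(=O)(=O)c1ccc(C)cc1)C(=O)OC(C)(C)C | intermediate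
14 | tert-butyl (2E)-2-{[5-methoxy-2-(methoxycarbonyl)-3-pentanoylphenoxy]methylidene}heptanoate | CCCCC/C(=C\Oc1cc(OC)cc(C(=O)CCCC)c1C(=O)OC)C(=O)OC(C)(C)C | intermediate
15 | (2E)-2-{[5-methoxy-2-(methoxycarbonyl)-3-pentanoylphenoxy]methylidene}heptanoic acid | CCCCC/C(=C\Oc1cc(OC)cc(C(=O)CCCC)c1C(=O)OC)C(=O)O | intermediate
16 | (2E)-2-{[5-methoxy-2-(methoxycarbonyl)-3-pentanoylphenoxy]methylidene}heptanoyl chloride | CCCCC/C(=C\Oc1cc(OC)cc(C(=O)CCCC)c1C(=O)OC)C(Cl)=O | intermediate
17 | methyl 2-{[(1E)-2-(diazoacetyl)hept-1-en-1-yl]oxy}-4-methoxy-6-pentanoylbenzoate | CCCCC/C(=C\Oc1cc(OC)cc(C(=O)CCCC)c1C(=O)OC)C(=O)C=[N+]=[N-] | intermediate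
18 | trichloroethylene | ClC=C(Cl)Cl | starting material
19 | 2-{[(E)-1,2-dichloroethenyl]oxy}-2-methylpropane | CC(C)(C)O/C(Cl)=C\Cl | intermediate
20 | lithium tert-butoxyethynide (not isolated) | [Li]C#COC(C)(C)C | intermediate
21 | tert-butoxyethyne | C#COC(C)(C)C | intermediate
22 | methyl 4-methoxy-2-{[(1E)-2-(2-oxoethenyl)hept-1-en-1-yl]oxy}-6-pentanoylbenzoate (vinylketene, not isolated) | CCCCC/C(=C\Oc1cc(OC)cc(C(=O)CCCC)c1C(=O)OC)C=C=O | intermediate
23 | methyl 2-{[(1E)-2-(2-tert-butoxy-4-oxocyclobut-2-en-1-yl)hept-1-en-1-yl]oxy}-4-methoxy-6-pentanoylbenzoate (racemic, not isolated) | CCCCC/C(=C\Oc1cc(OC)cc(C(=O)CCCC)c1C(=O)OC)C1C(=O)C=C1OC(C)(C)C | intermediate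
24 | methyl 2-{[(1E,3E)-4-tert-butoxy-6-oxo-2-pentylhexa-1,3,5-trien-1-yl]oxy}-4-methoxy-6-pentanoylbenzoate (dienylketene, not isolated) | CCCCC/C(=C\Oc1cc(OC)cc(C(=O)CCCC)c1C(=O)OC)/C=C(/OC(C)(C)C)C=C=O | intermediate
25 | methyl 2-[(4-tert-butoxy-2-oxo-6-pentylcyclohexa-3,5-dien-1-yl)oxy]-4-methoxy-6-pentanoylbenzoate (racemic, not isolated) | CCCCCC1=CC(OC(C)(C)C)=CC(=O)C1Oc1cc(OC)cc(C(=O)CCCC)c1C(=O)OC | intermediate
26 | methyl 2-(4-tert-butoxy-2-hydroxy-6-pentylphenoxy)-4-methoxy-6-pentanoylbenzoate | CCCCCc1cc(OC(C)(C)C)cc(O)c1Oc1cc(OC)cc(C(=O)CCCC)c1C(=O)OC | intermediate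
27 | methyl 2-(2,4-dihydroxy-6-pentylphenoxy)-4-methoxy-6-pentanoylbenzoate | CCCCCc1cc(O)cc(O)c1Oc1cc(OC)cc(C(=O)CCCC)c1C(=O)OC | target

## Step count and least certain steps

Total step count: 17. Longest linear sequence: 12 steps (steps 1–6, 10–13, 16 and 17, from 3,5-dimethoxybenzaldehyde 1).

**Step 16 (key step).**
- What may go wrong: the beta-aryloxy vinylketene 22 may be diverted before it meets the alkyne, by four-electron closure to a 4-aryloxycyclobutenone that reopens only slowly, or by dimerisation. The thermally fragile ynol ether 21 may be lost by retro-ene fragmentation if the mixture warms. A light source with an ultraviolet tail would start gamma-hydrogen abstraction at the ring B ketone.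
- Fallback: leave ketene chemistry and form the diaryl ether by a Cu(OAc)2-mediated coupling. It sets out from phenol 9 and rejoins the route at target 27.
  - 5-Pentylbenzene-1,3-diol F1 would be converted with chloromethyl methyl ether and iPr2NEt into 1,3-bis(methoxymethoxy)-5-pentylbenzene F2.
  - Bromination with NBS, with the same regiochemistry as step 1, would give 2-bromo-1,5-bis(methoxymethoxy)-3-pentylbenzene F3.
  - Bromine–lithium exchange with n-BuLi and quenching with B(OiPr)3 would give [2,4-bis(methoxymethoxy)-6-pentylphenyl]boronic acid F4.
  - Chan–Lam coupling of F4 with 9 (Cu(OAc)2, pyridine, molecular sieves, air, CH2Cl2, rt) would give methyl 2-[2,4-bis(methoxymethoxy)-6-pentylphenoxy]-4-methoxy-6-pentanoylbenzoate F5.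
  - HCl in methanol would remove both acetals and give 27.
  - The coupling is hindered and is expected to be inefficient, but every reaction type in it is established.

**Step 13.**
- What may go wrong: 1,3-dipolar cycloaddition of diazomethane to the conjugated double bond of 16 or 17 (pyrazoline formation), or capture of hydrogen chloride by the product to give a chloromethyl ketone.
- Fallback: install the diazo group by diazo transfer instead of acylating a diazoalkane. It sets out from acid chloride 16 and returns at 17.
  - C-Acylation of tert-butyl acetoacetate under soft enolisation (MgCl2, pyridine, CH2Cl2) would give tert-butyl (4E)-2-acetyl-4-{[5-methoxy-2-(methoxycarbonyl)-3-pentanoylphenoxy]methylidene}-3-oxononanoate F6.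
  - Trifluoroacetic acid would cleave the ester and cause decarboxylation to methyl 4-methoxy-2-{[(1E)-2-(3-oxobutanoyl)hept-1-en-1-yl]oxy}-6-pentanoylbenzoate F7.
  - Regitz diazo transfer (4-acetamidobenzenesulfonyl azide, Et3N) is selective for the 1,3-diketone over the ring B ketone and would give methyl 2-{[(1E)-2-(2-diazo-3-oxobutanoyl)hept-1-en-1-yl]oxy}-4-methoxy-6-pentanoylbenzoate F8.
  - Cold aqueous KOH in MeCN would remove the unhindered acetyl group and give 17. This last operation needs care, because hydroxide can also attack the beta carbon of the enol ether.

**Step 10.**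
- What may go wrong: attack of the phenoxide at sulfur (sulfonyl transfer back to the enolate of 12) instead of at the beta carbon, and base-induced intramolecular Claisen closure of the ring B keto ester if the mixture has to be heated.
- Fallback: make the vinyl C–O bond by conjugate addition and add the pentyl group afterwards. It sets out from 9 and returns at 14.
  - DABCO-catalysed addition of 9 to tert-butyl propiolate would give tert-butyl (2E)-3-[5-methoxy-2-(methoxycarbonyl)-3-pentanoylphenoxy]prop-2-enoate F9.
  - Bromine addition followed by Et3N-induced loss of hydrogen bromide would give tert-butyl (2Z)-2-bromo-3-[5-methoxy-2-(methoxycarbonyl)-3-pentanoylphenoxy]prop-2-enoate F10.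
  - Negishi coupling with pentylzinc bromide (Pd(PPh3)4, THF, rt) proceeds with retention and tolerates the ketone, and would give 14.

**Step 4.**
- What may go wrong: over-oxidation by KMnO4 (cleavage next to the new enolisable ketone, or attack on the electron-rich ring), or relactonisation to 5 before oxidation is complete.
- Fallback: avoid the phthalide. It sets out from alcohol 3 and returns at ester 8, bypassing 5, 6 and 7.
  - Oxidation of 3 with MnO2 in CH2Cl2 would give 1-(2-bromo-3,5-dimethoxyphenyl)pentan-1-one F11.
  - Methoxycarbonylation (Pd(OAc)2, Xantphos, CO, MeOH, Et3N, 80 °C) would give 8 directly. Any alkylidenephthalide formed from the acylpalladium intermediate and the ketone enol would be opened to the same keto ester by methanol and base.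

## Further compounds

F1 | step 16 | 5-pentylbenzene-1,3-diol | CCCCCc1cc(O)cc(O)c1
F2 | step 16 | 1,3-bis(methoxymethoxy)-5-pentylbenzene | CCCCCc1cc(OCOC)cc(OCOC)c1
F3 | step 16 | 2-bromo-1,5-bis(methoxymethoxy)-3-pentylbenzene | CCCCCc1cc(OCOC)cc(OCOC)c1Br
F4 | step 16 | [2,4-bis(methoxymethoxy)-6-pentylphenyl]boronic acid | CCCCCc1cc(OCOC)cc(OCOC)c1B(O)O
F5 | step 16 | methyl 2-[2,4-bis(methoxymethoxy)-6-pentylphenoxy]-4-methoxy-6-pentanoylbenzoate | CCCCCc1cc(OCOC)cc(OCOC)c1Oc1cc(OC)cc(C(=O)CCCC)c1C(=O)OC
F6 | step 13 | tert-butyl (4E)-2-acetyl-4-{[5-methoxy-2-(methoxycarbonyl)-3-pentanoylphenoxy]methylidene}-3-oxononanoate | CC(=O)C(C(=O)OC(C)(C)C)C(=O)/C(CCCCC)=C/Oc1cc(OC)cc(C(=O)CCCC)c1C(=O)OC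
F7 | step 13 | methyl 4-methoxy-2-{[(1E)-2-(3-oxobutanoyl)hept-1-en-1-yl]oxy}-6-pentanoylbenzoate | CC(=O)CC(=O)/C(CCCCC)=C/Oc1cc(OC)cc(C(=O)CCCC)c1C(=O)OC
F8 | step 13 | methyl 2-{[(1E)-2-(2-diazo-3-oxobutanoyl)hept-1-en-1-yl]oxy}-4-methoxy-6-pentanoylbenzoate | CC(=O)C(=[N+]=[N-])C(=O)/C(CCCCC)=C/Oc1cc(OC)cc(C(=O)CCCC)c1C(=O)OC
F9 | step 10 | tert-butyl (2E)-3-[5-methoxy-2-(methoxycarbonyl)-3-pentanoylphenoxy]prop-2-enoate | CCCCC(=O)c1cc(OC)cc(O/C=C/C(=O)OC(C)(C)C)c1C(=O)OC
F10 | step 10 | tert-butyl (2Z)-2-bromo-3-[5-methoxy-2-(methoxycarbonyl)-3-pentanoylphenoxy]prop-2-enoate | CCCCC(=O)c1cc(OC)cc(O/C=C(\Br)C(=O)OC(C)(C)C)c1C(=O)OC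
F11 | step 4 | 1-(2-bromo-3,5-dimethoxyphenyl)pentan-1-one | CCCCC(=O)c1cc(OC)cc(OC)c1Br
A1 | alternative 1 | 2-[2,4-bis(methoxymethoxy)-6-pentylphenoxy]-6-(2-butyl-1,3-dioxolan-2-yl)-4-methoxybenzoic acid | CCCCCc1cc(OCOC)cc(OCOC)c1Oc1cc(OC)cc(C2(CCCC)OCCO2)c1C(O)=O
A2 | alternative 1 | 3-(2-butyl-1,3-dioxolan-2-yl)-5-methoxy-2-(trimethylsilyl)phenyl trifluoromethanesulfonate | CCCCC1(OCCO1)c1cc(OC)cc(OS(=O)(=O)C(F)(F)F)c1[Si](C)(C)C
A3 | alternative 1 | 2,4-bis(methoxymethoxy)-6-pentylphenol | CCCCCc1cc(OCOC)cc(OCOC)c1O
A4 | alternative 2 | methyl 3-[3-(2-butyl-1,3-dioxolan-2-yl)-5-methoxy-2-(methoxycarbonyl)phenoxy]-4,6-dioxo-2-pentylcyclohexane-1-carboxylate (mixture of stereoisomers) | CCCCCC1C(C(=O)OC)C(=O)CC(=O)C1Oc1cc(OC)cc(C2(CCCC)OCCO2)c1C(=O)OC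
A5 | alternative 2 | methyl 2-(2-butyl-1,3-dioxolan-2-yl)-4-methoxy-6-{[(3Z)-2-oxonon-3-en-3-yl]oxy}benzoate | CCCCC/C=C(\Oc1cc(OC)cc(C2(CCCC)OCCO2)c1C(=O)OC)C(C)=O
A6 | alternative 2 | dimethyl malonate | COC(=O)CC(=O)OC
A7 | alternative 3 | methyl 2-[2,4-bis(methoxymethoxy)-6-pentylphenoxy]-6-(2-butyl-1,3-dioxolan-2-yl)-4-methoxybenzoate | CCCCCc1cc(OCOC)cc(OCOC)c1Oc1cc(OC)cc(C2(CCCC)OCCO2)c1C(=O)OC
A8 | alternative 3 | 6-[2,4-bis(methoxymethoxy)-6-pentylphenoxy]-4-methoxy-2H-pyran-2-one | CCCCCc1cc(OCOC)cc(OCOC)c1Oc1cc(OC)cc(=O)o1
A9 | alternative 3 | methyl 3-(2-butyl-1,3-dioxolan-2-yl)prop-2-ynoate | CCCCC1(OCCO1)C#CC(=O)OC
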